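**Retrosynthetic overview**

1. Last disconnections: the free phenol of ring B (kept as a methoxymethyl ether) and the prenyl group at C8 of ring A (cross-coupling at a C8 chlorine). This leaves a chloro-bischromene.
2. Key disconnection: both pyran rings at once, each at C2–C3 and C4–C4a, by a twofold decarboxylative radical (4+2) annulation of a biphenyl bis(aryloxyisobutyric) redox-active ester with phenyl vinyl sulfoxide as acetylene equivalent. Loss of PhSOH in the same flask gives both C3=C4 olefins.
3. Enabling feature: in each chromene the gem-dimethyl carbon C2 is bound to the ring oxygen O1 (site of a tertiary α-aryloxy radical), C3 and C4 are two unsubstituted CH carbons, and each benzene ring has a single free ortho C–H (C4a). C8 is substituted (chlorine placeholder in ring A, protected hydroxyl in ring B) and C6 carries the biaryl bond.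
4. The bis-acid comes from a 4,4'-biphenyldiol by twofold Bargellini reaction (acetone supplies C2 and its methyls), and the biphenyl from a Suzuki–Miyaura coupling of two phenols. The prenyl olefin is withheld until after the radical step because it would trap the C2 radical by 6-exo cyclisation.
5. Ring order: both benzene rings are bought, the biaryl bond is made first, then the two pyran rings are formed together in the key step.

Key step: step 6

Remark: the target has no stereocentre; chromene locants are used throughout, unprimed for ring A (the chromene that ends with the prenyl group) and primed for ring B (the chromene that ends with the free hydroxyl).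

**Route**

Step 1
Reactants: 1 4-bromo-2-hydroxybenzaldehyde
Product: 2 4-bromo-2-(methoxymethoxy)benzaldehyde
Conditions: MOMCl (1.3 equiv), iPr2NEt (1.5 equiv), CH2Cl2, 0 °C → rt
Reagents that add atoms: chloromethyl methyl ether (MOMCl), COCCl
Why: O-alkylation of the phenol by the α-chloro ether (Williamson-type etherification through the methoxymethyl oxocarbenium ion) should protect the oxygen that becomes the free hydroxyl of ring B.

Step 2
Reactants: 2 4-bromo-2-(methoxymethoxy)benzaldehyde
Product: 4 4-bromo-2-(methoxymethoxy)phenol, via aryl formate 3 (not isolated)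
Conditions: mCPBA (1.3 equiv), CH2Cl2, 0 °C → rt; aqueous wash; then K2CO3 (cat.), MeOH, rt
Reagents that add atoms: meta-chloroperoxybenzoic acid (mCPBA), OOC(=O)c1cccc(Cl)c1
Why: Baeyer–Villiger (Dakin-type) oxidation, in which the aryl group with its ortho oxygen migrates to give the formate that base-catalysed methanolysis cleaves, should place the free hydroxyl para to bromine and so tell the two catechol oxygens apart.

Step 3
Reactants: 4 4-bromo-2-(methoxymethoxy)phenol; 5 3-chloro-4-hydroxyphenylboronic acid
Product: 6 3-chloro-3'-(methoxymethoxy)-[1,1'-biphenyl]-4,4'-diol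
Conditions: Pd(PPh3)4 (3 mol%), K2CO3 (3 equiv), 1,4-dioxane/H2O (4:1), 85 °C
Reagents that add atoms: none
Why: Suzuki–Miyaura coupling, in which zerovalent palladium with triphenylphosphine inserts into the C–Br bond but not into the C–Cl bond and both phenols are tolerated as phenoxides, should give the biaryl with the chlorine kept for step 7.

Step 4
Reactants: 6 3-chloro-3'-(methoxymethoxy)-[1,1'-biphenyl]-4,4'-diol
Product: 7 2,2'-{[3-chloro-3'-(methoxymethoxy)-[1,1'-biphenyl]-4,4'-diyl]bis(oxy)}bis(2-methylpropanoic acid)
Conditions: CHCl3 (8 equiv), NaOH (powdered, 16 equiv), acetone, 0 °C → reflux; then 1 M HCl to pH 3, 0 °C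
Reagents that add atoms: acetone, CC(C)=O; chloroform, ClC(Cl)Cl; sodium hydroxide, [Na+].[OH-]
Why: Bargellini reaction, in which each phenoxide opens the gem-dichloroepoxide formed from acetone and trichloromethide at its tertiary carbon and hydroxide completes the carboxylate, should make both hindered aryl–O–CMe2 bonds without substitution at a tertiary halide.

Step 5
Reactants: 7 2,2'-{[3-chloro-3'-(methoxymethoxy)-[1,1'-biphenyl]-4,4'-diyl]bis(oxy)}bis(2-methylpropanoic acid)
Product: 8 bis(1,3-dioxoisoindolin-2-yl) 2,2'-{[3-chloro-3'-(methoxymethoxy)-[1,1'-biphenyl]-4,4'-diyl]bis(oxy)}bis(2-methylpropanoate)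
Conditions: N-hydroxyphthalimide (2.4 equiv), DIC (2.4 equiv), DMAP (0.1 equiv), CH2Cl2, 0 °C → rt
Reagents that add atoms: N-hydroxyphthalimide, ON1C(=O)c2ccccc2C1=O
Why: Carbodiimide (Steglich-type) esterification should turn both tertiary acids into redox-active N-acyloxyphthalimides, a transformation that is routine for α-aryloxyisobutyric acids.

Step 6
Reactants: 8 bis(1,3-dioxoisoindolin-2-yl) 2,2'-{[3-chloro-3'-(methoxymethoxy)-[1,1'-biphenyl]-4,4'-diyl]bis(oxy)}bis(2-methylpropanoate); 9 phenyl vinyl sulfoxide (10 equiv)
Product: 11 8-chloro-8'-(methoxymethoxy)-2,2,2',2'-tetramethyl-2H,2'H-6,6'-bichromene, via bis(4-phenylsulfinylchroman) 10 (not isolated)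
Conditions: fac-Ir(ppy)3 (2 mol%), MeCN (degassed, 0.05 M), 450 nm LEDs, 25 °C; then solvent switch to PhMe, 110 °C
Reagents that add atoms: none
Why: Proposed new method: photoexcited fac-Ir(ppy)3 reduces each N-acyloxyphthalimide, loss of CO2 gives the tertiary α-aryloxy radical at C2, which adds in Giese fashion to the unsubstituted terminus of 9 (C2–C3 bond), and the resulting α-sulfinyl radical at C4 attacks the free ortho carbon C4a (C4–C4a bond) before tetravalent iridium oxidises the cyclohexadienyl radical and phthalimide anion removes the proton, so the cycle is redox-neutral. The closest known reaction types are the photoredox radical (4+2) annulation of α-aryloxy N-acyloxyphthalimides with electron-poor alkenes to chromans and the use of phenyl vinyl sulfoxide as an acetylene equivalent in cycloadditions; new here are the sulfoxide acceptor, the twofold course and the in-flask thermal syn-elimination that turns each C4 sulfoxide into the C3=C4 olefin. Each pyran ring closes by 6-endo attack of the C4 radical on the arene (homolytic aromatic substitution), the 5-exo ipso attack at C8a being reversible and unproductive. The carbon and sulfur stereocentres of 10 form without control and are all erased by the elimination, and the ring fixes the cis olefin geometry, so the product has no stereocentre. The step needs one site of ring closure per arene and one direction of elimination: C8 is blocked by chlorine in ring A and by the methoxymethoxy group in ring B and C6 by the biaryl bond, so only C4a carries an ortho hydrogen, and only C3 carries a hydrogen beta to sulfur. The aryl chloride lies far outside the reducing power of the excited photocatalyst and should stay for step 7.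

Step 7
Reactants: 11 8-chloro-8'-(methoxymethoxy)-2,2,2',2'-tetramethyl-2H,2'H-6,6'-bichromene; 12 3-methylbut-2-en-1-ylzinc bromide (2 equiv, THF solution)
Product: 13 8'-(methoxymethoxy)-2,2,2',2'-tetramethyl-8-(3-methylbut-2-en-1-yl)-2H,2'H-6,6'-bichromene
Conditions: Pd(OAc)2 (3 mol%), CPhos (6 mol%), THF, rt → 45 °C
Reagents that add atoms: none
Why: Negishi cross-coupling, in which zerovalent palladium with a bulky dialkylbiarylphosphine inserts into the C8–Cl bond and reductive elimination takes place at the unsubstituted CH2 terminus of the prenyl ligand, should give the linear prenyl arene while the protected phenol offers no acidic proton to the zinc reagent.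

Step 8
Reactants: 13 8'-(methoxymethoxy)-2,2,2',2'-tetramethyl-8-(3-methylbut-2-en-1-yl)-2H,2'H-6,6'-bichromene
Product: 14 2,2,2',2'-tetramethyl-8-(3-methylbut-2-en-1-yl)-2H,2'H-[6,6'-bichromen]-8'-ol (target CNP0158232.0)
Conditions: HCl (2 M aq., cat.), MeOH, 40 °C
Reagents that add atoms: none
Why: Acid-catalysed acetal exchange (methanolysis of the methoxymethyl ether) should free the phenol under conditions that 2,2-dimethylchromenes tolerate, and no hydroxyl stands next to the prenyl group, so acid-induced chroman formation cannot occur.

**Compound list**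

1 | 4-bromo-2-hydroxybenzaldehyde | O=Cc1ccc(Br)cc1O | starting material
2 | 4-bromo-2-(methoxymethoxy)benzaldehyde | COCOc1cc(Br)ccc1C=O | intermediate
3 | 4-bromo-2-(methoxymethoxy)phenyl formate | COCOc1cc(Br)ccc1OC=O | intermediate (not isolated)
4 | 4-bromo-2-(methoxymethoxy)phenol | COCOc1cc(Br)ccc1O | intermediate
5 | 3-chloro-4-hydroxyphenylboronic acid | OB(O)c1ccc(O)c(Cl)c1 | starting material
6 | 3-chloro-3'-(methoxymethoxy)-[1,1'-biphenyl]-4,4'-diol | COCOc1cc(ccc1O)-c1ccc(O)c(Cl)c1 | intermediate
7 | 2,2'-{[3-chloro-3'-(methoxymethoxy)-[1,1'-biphenyl]-4,4'-diyl]bis(oxy)}bis(2-methylpropanoic acid) | COCOc1cc(ccc1OC(C)(C)C(O)=O)-c1ccc(OC(C)(C)C(O)=O)c(Cl)c1 | intermediate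
8 | bis(1,3-dioxoisoindolin-2-yl) 2,2'-{[3-chloro-3'-(methoxymethoxy)-[1,1'-biphenyl]-4,4'-diyl]bis(oxy)}bis(2-methylpropanoate) | COCOc1cc(ccc1OC(C)(C)C(=O)ON1C(=O)c2ccccc2C1=O)-c1ccc(OC(C)(C)C(=O)ON2C(=O)c3ccccc3C2=O)c(Cl)c1 | intermediate
9 | phenyl vinyl sulfoxide | C=CS(=O)c1ccccc1 | starting material
10 | 8-chloro-8'-(methoxymethoxy)-2,2,2',2'-tetramethyl-4,4'-bis(phenylsulfinyl)-6,6'-bichromane (mixture of diastereomers at C4, C4' and both sulfur atoms) | COCOc1cc(cc2c1OC(C)(C)CC2S(=O)c1ccccc1)-c1cc(Cl)c2OC(C)(C)CC(S(=O)c3ccccc3)c2c1 | intermediate (not isolated)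
11 | 8-chloro-8'-(methoxymethoxy)-2,2,2',2'-tetramethyl-2H,2'H-6,6'-bichromene | COCOc1cc(cc2C=CC(C)(C)Oc12)-c1cc(Cl)c2OC(C)(C)C=Cc2c1 | intermediate
12 | 3-methylbut-2-en-1-ylzinc bromide | CC(C)=CC[Zn]Br | starting material
13 | 8'-(methoxymethoxy)-2,2,2',2'-tetramethyl-8-(3-methylbut-2-en-1-yl)-2H,2'H-6,6'-bichromene | COCOc1cc(cc2C=CC(C)(C)Oc12)-c1cc(CC=C(C)C)c2OC(C)(C)C=Cc2c1 | intermediate
14 | 2,2,2',2'-tetramethyl-8-(3-methylbut-2-en-1-yl)-2H,2'H-[6,6'-bichromen]-8'-ol | CC(C)=CCc1cc(-c2cc(O)c3c(c2)C=CC(C)(C)O3)cc2c1OC(C)(C)C=C2 | target

**Step count and risks**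

Total step count: 8. Longest linear sequence: 8 steps (from 1 to 14).

Steps most likely to fail:

Step 6. The Giese addition of the tertiary C2 radical to the only weakly activated vinyl sulfoxide may be too slow. Oxidation of the radical to the oxocarbenium ion, hydrogen-atom capture, or reduction of the α-sulfinyl radical before ring closure could then take over, and the twofold course doubles the demand. The fallback uses the classical chromene synthesis and sets out from 6. Twofold O-alkylation with 3-chloro-3-methylbut-1-yne (CuCl2·2H2O cat., DBU, MeCN, 0 °C) should give 3-chloro-3'-(methoxymethoxy)-4,4'-bis[(2-methylbut-3-yn-2-yl)oxy]-1,1'-biphenyl F1. Heating F1 in N,N-diethylaniline or xylene (140–180 °C) should trigger on each ring the aryl propargyl ether Claisen rearrangement, 1,5-hydrogen shift and oxa-6π electrocyclisation at the only free ortho position. This comes back to the route at 11.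

Step 7. Oxidative addition into the electron-rich, ortho-oxygenated C8–Cl bond may be slow, and bond formation at the substituted terminus of the prenyl group (reverse prenylation) may compete. The fallback inverts the polarity and sets out from 11. Miyaura borylation of the aryl chloride (Pd2(dba)3, XPhos, B2pin2, KOAc, 1,4-dioxane, 100 °C) should give 2-[8'-(methoxymethoxy)-2,2,2',2'-tetramethyl-2H,2'H-[6,6'-bichromen]-8-yl]-4,4,5,5-tetramethyl-1,3,2-dioxaborolane F2. Suzuki-type allylation of F2 with prenyl bromide (Pd(PPh3)4, K2CO3, THF/H2O, 60 °C) should join the aryl group to the unsubstituted terminus of the π-prenyl palladium intermediate. This comes back to the route at 13.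

Step 4. Etherification of the two ortho-substituted phenoxides may stay incomplete, and ring formylation by dichlorocarbene may compete. The fallback sets out from 6. Twofold alkylation with ethyl 2-bromo-2-methylpropanoate (Cs2CO3, DMF, 70 °C) should give diethyl 2,2'-{[3-chloro-3'-(methoxymethoxy)-[1,1'-biphenyl]-4,4'-diyl]bis(oxy)}bis(2-methylpropanoate) F3. Saponification of F3 (LiOH, THF/MeOH/H2O, rt; then acidification to pH 3 at 0 °C) comes back to the route at 7.

**Further compounds**

F1 | step 6 | 3-chloro-3'-(methoxymethoxy)-4,4'-bis[(2-methylbut-3-yn-2-yl)oxy]-1,1'-biphenyl | COCOc1cc(ccc1OC(C)(C)C#C)-c1ccc(OC(C)(C)C#C)c(Cl)c1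
F2 | step 7 | 2-[8'-(methoxymethoxy)-2,2,2',2'-tetramethyl-2H,2'H-[6,6'-bichromen]-8-yl]-4,4,5,5-tetramethyl-1,3,2-dioxaborolane | COCOc1cc(cc2C=CC(C)(C)Oc12)-c1cc(B2OC(C)(C)C(C)(C)O2)c2OC(C)(C)C=Cc2c1
F3 | step 4 | diethyl 2,2'-{[3-chloro-3'-(methoxymethoxy)-[1,1'-biphenyl]-4,4'-diyl]bis(oxy)}bis(2-methylpropanoate) | CCOC(=O)C(C)(C)Oc1ccc(cc1OCOC)-c1ccc(OC(C)(C)C(=O)OCC)c(Cl)c1
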